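I read your two runs before reckoning.

| setting | larch | alder | flask |
|---|---|---|---|
| substrate | 0.30 M | 0.20 M | 0.30 M |
| solid reagent | 0.54 M | 0.54 M | 0.540 M |
| capture agent | 0.090 M | 0.090 M | 0.0900 M |
| remark | the very flask that is asked about, followed so far | run made earlier |  |
| time |  |  | 30 h |

- larch (time / h: target / %): 2.00: 0.4; 5.00: 6.0; 10.0: 13.7; 15.0: 22.6
- alder (time / h: target / %): 8.00: 10.0; 15.0: 28.7; 25.0: 48.0; 30.0: 53.8

(scatter of a reading: 1 percentage point)

- given per volume of solution although it is solid: solid reagent
- at the start none of the solid reagent is in solution
- partner is what solid reagent becomes in solution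

* the target standing at 30 h, as a percentage of the substrate charged
* concentration of partner in solution at 3.0 h, in percent of saturation
* the change that raises the amount of target at 30 h, in percent of the substrate charged most ("none" if none brings more than 2 percentage points) (beta / epsilon / none)
* amount of target at 30 h, in percent of the substrate charged, after beta

- beta: doubling the solubility of the solid reagent, all else as stated
- epsilon: doubling the dissolution coefficient of the solid reagent, all else as stated

1. I took the straight-stretch rate R, the molar target made per hour, from larch between 5.00 h and 15.0 h: R = 0.00498 M/h. Alder gave 0.00534 M/h between 8.00 h and 15.0 h, although larch held 1.50 times its substrate. At this early end, the rate looked zero order in substrate.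

2. For the late end I defined U as substrate charged minus target. Alder held R as far as its 15.0 h reading, where U was 0.143 M. It then slowed to 0.00386 M/h up to 25.0 h, less than before.

3. I joined the ends. Running larch on at R from its 15.0 h reading gave 47.5% at 30 h. U was then 0.157 M, still above alder's 0.143 M, so I kept the line straight to the end.

4. Your forecast gave 41%, 15% of saturation, beta and 58%, holding that “capture exhaustion probably causes the falloff”. My figure stood 6.5 percentage points higher. I reckoned nothing of my own for the other answers.

5. The flask gave 48.5% at 30 h, partner at 13.9% of saturation at 3.0 h, beta as the best change, and 72.7% after it. adduct → target (k = 1.00 × 10⁻⁴ /s); substrate + partner ⇌ adduct (K = 3.20 /M, k = 0.00500 /M/s); capture agent + adduct → trapped intermediate (k = 3.20 × 10⁻⁴ /M/s); solid reagent ⇌ partner, rate k4*(cs4 - [partner]) while solid is left; crystals form when [partner] > cs4 (solubility = 0.0880 M, k = 3.40 × 10⁻⁵ /s)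

6. At 30.0 h, adduct was being made at 0.949 times the rate it was used up. From 22.9% at 15.0 h, the flask made target at 0.00513 M/h on average up to 30 h, against R = 0.00498 M/h. A second flask of the same recipe, read at 20 h, was put by R at 30.9%, and it stood at 32.0%.

(The readings stem from a simulated flask from invented constants, noise included.)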